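The readings are simulated for substances that don't exist, and the scatter is random.

Time was what I first held the rate against, in flasks set out here:

| flask | starting material | enzyme | remark | time |
|---|---|---|---|---|
| alpha | 0.10 M | 59 µM | run made earlier |  |
| zeta | 0.050 M | 59 µM | run made earlier |  |
| delta | 0.075 M | 59 µM | run made earlier |  |
| beta | 0.10 M | 88 µM | run made earlier |  |
| maple | 0.10 M | 59 µM | one stirred flow tank at steady state, fed with the mixture as stated, mean residence time 8.0 min |  |
| larch | 0.10 M | 59 µM | a closed flask charged with all of it at once and left for 8.0 min | 8.0 min |
| elm | 0.10 M (fed, over 6.40 min) | 59 µM | a stirred flask in which starting material is dosed at a steady rate over 6.40 min without added volume, worked up at 8.0 min | 8.0 min |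
| alder | 0.10 M | 59 µM | a single well-mixed tank run continuously and read at steady state, 80.0 min in it on average |  |

| run | time / min | product / % |
|---|---|---|
| alpha | 0.417 | 6.8 |
| alpha | 0.833 | 13.1 |
| alpha | 2.00 | 26.2 |
| alpha | 5.00 | 49.3 |
| zeta | 0.417 | 10.4 |
| zeta | 0.833 | 19.2 |
| zeta | 2.00 | 38.1 |
| zeta | 5.00 | 65.5 |
| delta | 0.667 | 12.8 |
| delta | 1.50 | 24.8 |
| delta | 3.00 | 41.2 |
| delta | 5.00 | 56.7 |
| beta | 0.667 | 14.3 |
| beta | 1.50 | 29.1 |
| beta | 3.00 | 46.2 |
| beta | 5.00 | 60.9 |

(scatter of a reading: 0.3 percentage points)

- the stated concentrations are those of everything mixed, before any reaction; amounts are the same in each set-up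
- the feed brings no volume worth counting
- the earlier runs were made in a closed, stirred flask

- order of the set-ups by the amount of product at the outlet or at the end, in percent of the starting material put in, highest first (maple / larch / elm / alder)
- amount of product at the outlet or at the end, in percent of the starting material put in, maple
- amount of product at the outlet or at the end, in percent of the starting material put in, larch
- amount of product at the outlet or at the end, in percent of the starting material put in, elm
- amount of product at the outlet or at the end, in percent of the starting material put in, alder

I wrote each rate as the time constant of one molecule of starting material: its amount over its rate of loss. At the start this was 5.92 min in alpha and 3.80 min in zeta. So it climbs with starting material: read from these two runs, it stands on a base of 1.76 min and gains one base more for each 0.0407 M of starting material. This is saturation, and it slows fresh alpha by a factor 3.36.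

Between 2.00 min and 5.00 min the constants stood above this fresh line by a factor 1.82 in alpha and 1.89 in zeta, while alpha held more product, 0.0378 M against 0.0259 M. These two factors do not separate a term in product from the age of the enzyme, so reading the factor as age was my choice. Beta's 29.1% at 1.50 min equals 2.24 min of alpha's enzyme-time, just past alpha's 26.2% at 2.00 min, so I took the ageing as second order in enzyme: a slowing of one plus time over an ageing time of 4.10 min.

Summed, that leaves larch a working time of 4.44 min in 8.0 min, counted in fresh minutes. A molecule dosed into elm gets what remains after its arrival. This remaining working time, averaged over the feed, is 2.21 min, half of larch's. Against a time constant of 3.91 min, taken at 0.0500 M, I reckoned elm at 43.2%.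

The forecast read “Michaelis–Menten kinetics with strong product inhibition” and gave maple 48.4%, larch 63.6%, elm 51% and alder 88%, in the order alder > larch > elm > maple. Its elm is higher than mine, and mine falls below its maple.

The flasks gave maple 51.2%, larch 62.8%, elm 41.4% and alder 87.2%, in the order alder > larch > maple > elm.

    starting material + enzyme → product + enzyme, rate k1*[starting material]*[enzyme]/(1 + ([starting material]/Km1)) (44.0 mM, k = 160 M⁻¹ s⁻¹)
    2 enzyme → spent catalyst (k = 38.0 M⁻¹ s⁻¹)

At 4.00 min larch and elm each held 48.2% of their enzyme, yet larch had 43.0% product and elm 19.7%. Elm's 2.21 min of remaining working time, against larch's 4.44 min, had given 43.2%, and elm stood at 41.4%. In the neighbour flask, like elm but with 1.0 × 10⁻⁴ M of enzyme, the ageing time shortens to 2.42 min and the remaining working time, in elm's enzyme, becomes 2.78 min, a factor 1.26 on elm's 2.21 min, which gives 50.9%; the computed flask gave 49.3%.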